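**Retrosynthetic overview** (rings: A = five-membered enol-acetate ring, B = dihydropyran, C = seven-membered carbocycle, D = cyclohexene, E = pyrrolidine, F = azepanone)
1. Target ⇐ O-acetylation of the ring A enol; ring F by intramolecular Mannich reaction (N–CH2–C); ring E by carbinolamine formation between a primary amine and the ring D ketone.
2. Ring B ⇐ SN2′ displacement of an α′-pivaloyloxy group by a pendant alcohol; ring D ⇐ Mukaiyama aldol of a methyl ketone onto a 1,2-dione.
3. Key step: rings A + C together by an allenic Pauson–Khand [2+2+1] cycloaddition, preceded in the same flask by a [3,3] acyloxy shift.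
4. Allenyne ⇐ butyrolactone template: (S)-epichlorohydrin + malonate → cyclopropane lactone → cuprate opening → anti C-methylation (quaternary centre) → alkyne.
5. Forward ring order: lactone template → A + C → D → B → E + F.

Assumption: the methyl-bearing carbon next to the ring F ketone is epimerisable, and the epimer drawn in the target is the thermodynamically preferred one in the cage.

The route is a paper proposal; none of it has been run, and the SMILES were written by hand and not machine-checked.

**Step 1**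
Reactants: 1 (S)-epichlorohydrin; 2 diethyl malonate
Product: 3 ethyl (1R,5S)-2-oxo-3-oxabicyclo[3.1.0]hexane-1-carboxylate
Conditions: NaOEt, EtOH, reflux
Reagents that add atoms: none
Why: Double alkylation/lactonisation: malonate opens the epoxide at CH2, the alkoxide re-closes to the transposed epoxide, and 3-exo-tet C-alkylation with inversion followed by lactonisation gives the cyclopropane lactone, so the ring-fusion methine is the stereocentre bought with 1.

**Step 2**
Reactants: 3
Product: 4 ethyl (4S)-4-[2-(1,3-dioxolan-2-yl)ethyl]-2-oxotetrahydrofuran-3-carboxylate (C3 epimers)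
Conditions: (1,3-dioxolan-2-ylmethyl)MgBr, CuI (copper monoiodide, 10 mol %), THF, −30 °C; aq. NH4Cl
Reagents that add atoms: (1,3-dioxolan-2-ylmethyl)magnesium bromide, Br[Mg]CC1OCCO1
Why: Copper-catalysed homoconjugate (1,5-) addition of the Grignard reagent to the doubly activated cyclopropane occurs at its CH2 and leaves the methine stereocentre untouched.

**Step 3**
Reactants: 4
Product: 6 3-[(3S)-5-oxotetrahydrofuran-3-yl]propanal, via dioxolane lactone 5 (not isolated)
Conditions: LiCl, DMSO, H2O, 140 °C; then 1 M HCl, THF, 23 °C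
Reagents that add atoms: water, O
Why: Krapcho dealkoxycarbonylation removes the activating ester and the acidic work-up hydrolyses the acetal to the aldehyde, neither touching the stereocentre.

**Step 4**
Reactants: 6; 7 tert-butyl(but-3-yn-1-yloxy)dimethylsilane
Product: 9 (4S)-4-[7-(tert-butyldimethylsilyloxy)-3-hydroxyhept-4-yn-1-yl]dihydrofuran-2(3H)-one (carbinol epimers), via lithium acetylide 8 (not isolated)
Conditions: 7, n-BuLi, THF, −78 °C; then 6, −78 °C; aq. NH4Cl
Reagents that add atoms: none
Why: 1,2-Addition of the lithium acetylide to the aldehyde is much faster than attack on the lactone at −78 °C, and the new carbinol centre is irrelevant because it is erased in step 12.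

**Step 5**
Reactants: 9
Product: 10 7-(tert-butyldimethylsilyloxy)-1-[(3S)-5-oxotetrahydrofuran-3-yl]hept-4-yn-3-yl pivalate (carbinol epimers)
Conditions: PivCl, pyridine, DMAP (cat.), CH2Cl2, 0 → 23 °C
Reagents that add atoms: pivaloyl chloride, CC(C)(C)C(Cl)=O
Why: O-Acylation of the propargylic alcohol installs the ester that migrates in the later [3,3] shift and that is robust to the base and organolithium steps in between.

**Step 6**
Reactants: 10
Product: 12 7-(tert-butyldimethylsilyloxy)-1-[(3S,4S)-4-formyl-4-methyl-5-oxotetrahydrofuran-3-yl]hept-4-yn-3-yl pivalate, via sodium hydroxymethylene-lactone enolate 11 (not isolated)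
Conditions: NaH, HCO2Et, EtOH (cat.), THF, 0 → 23 °C; then MeI, DMF, 23 °C
Reagents that add atoms: ethyl formate, CCOC=O; iodomethane, CI
Why: Claisen formylation gives the stabilised enolate, whose C-methylation takes place anti to the neighbouring side chain of the butyrolactone, so the quaternary centre (methyl trans to the chain, formyl cis) is set by the epichlorohydrin-derived methine.

**Step 7**
Reactants: 12
Product: 13 7-(tert-butyldimethylsilyloxy)-1-[(3S,4S)-4-ethynyl-4-methyl-5-oxotetrahydrofuran-3-yl]hept-4-yn-3-yl pivalate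
Conditions: TMSCHN2, n-BuLi, THF, −78 °C; then 12, −78 → 0 °C
Reagents that add atoms: (trimethylsilyl)diazomethane, C[Si](C)(C)C=[N+]=[N-]
Why: Colvin homologation (addition, Peterson elimination, loss of N2, 1,2-H shift of the alkylidene carbene) turns the non-enolisable aldehyde into the terminal alkyne without alkoxide that could deformylate or open the lactone.

**Step 8**
Reactants: 13
Product: 14 7-(tert-butyldimethylsilyloxy)-1-[(2S,3S)-3-ethynyl-1-hydroxy-3-methyl-4-oxopentan-2-yl]hept-4-yn-3-yl pivalate (open form of the cyclic hemiketal)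
Conditions: MeLi (2.1 equiv), THF, −78 °C; AcOH, −78 °C
Reagents that add atoms: methyllithium, [Li]C
Why: After deprotonation of the alkyne, MeLi adds once to the lactone (nucleophilic acyl addition) because the tetrahedral lithium hemiketal persists at −78 °C, giving the methyl ketone and freeing the primary alcohol while the hindered pivalate survives.

**Step 9**
Reactants: 14
Product: 15 1-{(2S,3S)-1-[bis(tert-butoxycarbonyl)amino]-3-ethynyl-3-methyl-4-oxopentan-2-yl}-7-(tert-butyldimethylsilyloxy)hept-4-yn-3-yl pivalate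
Conditions: HN(Boc)2, PPh3, DIAD, THF, 0 → 23 °C
Reagents that add atoms: di-tert-butyl iminodicarbonate, CC(C)(C)OC(=O)NC(=O)OC(C)(C)C
Why: Mitsunobu reaction of the primary alcohol with the acidic imide installs the protected nitrogen at a non-stereogenic CH2.

**Step 10**
Reactants: 15
Product: 16 1-{(2S,3S)-1-[bis(tert-butoxycarbonyl)amino]-4-(tert-butyldimethylsilyloxy)-3-ethynyl-3-methylpent-4-en-2-yl}-7-(tert-butyldimethylsilyloxy)hept-4-yn-3-yl pivalate
Conditions: TBSOTf, Et3N, CH2Cl2, −78 °C
Reagents that add atoms: tert-butyldimethylsilyl trifluoromethanesulfonate, CC(C)(C)[Si](C)(C)OS(=O)(=O)C(F)(F)F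
Why: Soft enolisation of the methyl ketone, which can enolise only toward its CH3, fixes the nucleophilic carbon of the later aldol as a silyl enol ether.

**Step 11**
Reactants: 16
Product: 17 1-{(2S,3S)-1-[bis(tert-butoxycarbonyl)amino]-4-(tert-butyldimethylsilyloxy)-3-(3,4-dioxohex-1-yn-1-yl)-3-methylpent-4-en-2-yl}-7-(tert-butyldimethylsilyloxy)hept-4-yn-3-yl pivalate
Conditions: 2-oxobutanoic acid, Cl2CHOMe, CH2Cl2, 23 °C, evaporate; then 16, CuI (5 mol %), Et3N, THF, 0 → 23 °C
Reagents that add atoms: 2-oxobutanoyl chloride, CCC(=O)C(Cl)=O (made in the flask from 2-oxobutanoic acid, CCC(=O)C(O)=O)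
Why: Copper-catalysed acylation of the terminal alkyne through its copper acetylide (acyl Sonogashira-type coupling) gives the ynedione under conditions that spare the enol ether, the carbamates and the esters.

**Step 12** (key step)
Reactants: 17
Product: 19 (4S,5S)-5-{[bis(tert-butoxycarbonyl)amino]methyl}-4-[1-(tert-butyldimethylsilyloxy)vinyl]-1-[2-(tert-butyldimethylsilyloxy)ethyl]-4-methyl-2-oxo-3-(2-oxobutanoyl)-1,2,4,5,6,7-hexahydroazulen-1-yl pivalate (C1 epimers), via allenyl pivalate 18 (not isolated)
Conditions: Rh2(O2CCF3)4 (2 mol %), PhMe, 50 °C; then [Rh(CO)2Cl]2 (5 mol %), CO (1 atm), 90 °C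
Reagents that add atoms: carbon monoxide, [C-]#[O+]
Why: A [3,3] (1,3-acyloxy) shift converts the propargylic pivalate into the allenyl pivalate, whose distal double bond combines with the alkyne and CO in an allenic Pauson–Khand [2+2+1] cycloaddition that closes ring A and the seven-membered ring C at once; the two existing centres are untouched and the new acyloxy-bearing centre is erased in step 14.

**Step 13**
Reactants: 19
Product: 20 tricyclic ketol (rings A/C/D) with an (R)-tertiary alcohol bearing the propanoyl group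
Conditions: BF3·OEt2, CH2Cl2, −78 °C; aq. NaHCO3
Reagents that add atoms: none
Why: Intramolecular Mukaiyama aldol addition of the silyl enol ether carbon to the ring-proximal carbonyl of the activated 1,2-dione through a six-membered transition state closes ring D; the carbinol epimer drawn (propanoyl on the face of the aminomethyl arm) is the one needed for bridging, and any minor epimer can equilibrate in step 15 by retro-aldol/aldol.

**Step 14**
Reactants: 20
Product: 22 tetracyclic pyran (rings A–D; ring A as the CH keto tautomer), via primary alcohol 21 (not isolated)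
Conditions: HF·pyridine, pyridine, THF, 0 → 23 °C; then Et3N, 40 °C
Reagents that add atoms: none
Why: Desilylation frees the primary alcohol, which adds 6-endo to the alkylidene carbon and expels pivalate (oxa-Michael addition–elimination, net SN2′); prototropy then gives the conjugated pyran enol ether, so ring B forms at the correct oxidation level without an oxidant.

**Step 15**
Reactants: 22
Product: 25 O-deacetyl target (hexacycle A–F; ring A keto tautomer), via ammonium trifluoroacetate 23 (not isolated), via carbinolamine 24 (not isolated)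
Conditions: CF3CO2H, CH2Cl2, 0 °C, evaporate; then 37% aq. CH2O, NaOAc, MeOH, 50 °C
Reagents that add atoms: formaldehyde, C=O
Why: Acidolysis removes both Boc groups, the freed amine closes onto the ring D ketone to the five-membered carbinolamine (ring E), and its N–H reacts with formaldehyde to an iminium that is trapped by the enol of the propanoyl ketone in an intramolecular Mannich reaction (ring F); the carbinolamine centre is dictated by the cage, and the methyl-bearing centre next to the ketone settles to the thermodynamic epimer.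

**Step 16**
Reactants: 25
Product: 26 CNP0309418.1 (target)
Conditions: Ac2O, Et3N, CH2Cl2, 0 °C
Reagents that add atoms: acetic anhydride, CC(=O)OC(C)=O
Why: Et3N removes the acidic ring A C–H (fulvenolate, a vinylogous 1,3-dicarbonyl anion) and kinetic O-acetylation gives the fulvene enol acetate, while the two tertiary alcohols and the tertiary amine are not acylated at 0 °C.

**Compound list**

1 | (S)-epichlorohydrin | ClC[C@@H]1CO1 | starting material
2 | diethyl malonate | CCOC(=O)CC(=O)OCC | starting material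
3 | ethyl (1R,5S)-2-oxo-3-oxabicyclo[3.1.0]hexane-1-carboxylate | O=C1OC[C@H]2C[C@@]12C(=O)OCC | intermediate
4 | ethyl (4S)-4-[2-(1,3-dioxolan-2-yl)ethyl]-2-oxotetrahydrofuran-3-carboxylate (C3 epimers) | CCOC(=O)C1[C@H](CCC2OCCO2)COC1=O | intermediate
5 | (4S)-4-[2-(1,3-dioxolan-2-yl)ethyl]dihydrofuran-2(3H)-one (dioxolane lactone) | O=C1C[C@H](CCC2OCCO2)CO1 | intermediate (not isolated)
6 | 3-[(3S)-5-oxotetrahydrofuran-3-yl]propanal | O=C1C[C@H](CCC=O)CO1 | intermediate
7 | tert-butyl(but-3-yn-1-yloxy)dimethylsilane | C#CCCO[Si](C)(C)C(C)(C)C | starting material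
8 | lithium acetylide of 7 | [Li]C#CCCO[Si](C)(C)C(C)(C)C | intermediate (not isolated)
9 | (4S)-4-[7-(tert-butyldimethylsilyloxy)-3-hydroxyhept-4-yn-1-yl]dihydrofuran-2(3H)-one (carbinol epimers) | O=C1C[C@H](CCC(O)C#CCCO[Si](C)(C)C(C)(C)C)CO1 | intermediate
10 | 7-(tert-butyldimethylsilyloxy)-1-[(3S)-5-oxotetrahydrofuran-3-yl]hept-4-yn-3-yl pivalate (carbinol epimers) | O=C1C[C@H](CCC(OC(=O)C(C)(C)C)C#CCCO[Si](C)(C)C(C)(C)C)CO1 | intermediate
11 | sodium enolate of the 4-(hydroxymethylene) derivative of 10 | [Na+].[O-]C=C1C(=O)OC[C@H]1CCC(OC(=O)C(C)(C)C)C#CCCO[Si](C)(C)C(C)(C)C | intermediate (not isolated)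
12 | 7-(tert-butyldimethylsilyloxy)-1-[(3S,4S)-4-formyl-4-methyl-5-oxotetrahydrofuran-3-yl]hept-4-yn-3-yl pivalate | C[C@@]1(C=O)[C@H](CCC(OC(=O)C(C)(C)C)C#CCCO[Si](C)(C)C(C)(C)C)COC1=O | intermediate
13 | 7-(tert-butyldimethylsilyloxy)-1-[(3S,4S)-4-ethynyl-4-methyl-5-oxotetrahydrofuran-3-yl]hept-4-yn-3-yl pivalate | C[C@@]1(C#C)[C@H](CCC(OC(=O)C(C)(C)C)C#CCCO[Si](C)(C)C(C)(C)C)COC1=O | intermediate
14 | 7-(tert-butyldimethylsilyloxy)-1-[(2S,3S)-3-ethynyl-1-hydroxy-3-methyl-4-oxopentan-2-yl]hept-4-yn-3-yl pivalate | CC(=O)[C@](C)(C#C)[C@@H](CO)CCC(OC(=O)C(C)(C)C)C#CCCO[Si](C)(C)C(C)(C)C | intermediate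
15 | 1-{(2S,3S)-1-[bis(tert-butoxycarbonyl)amino]-3-ethynyl-3-methyl-4-oxopentan-2-yl}-7-(tert-butyldimethylsilyloxy)hept-4-yn-3-yl pivalate | CC(=O)[C@](C)(C#C)[C@@H](CN(C(=O)OC(C)(C)C)C(=O)OC(C)(C)C)CCC(OC(=O)C(C)(C)C)C#CCCO[Si](C)(C)C(C)(C)C | intermediate
16 | silyl enol ether of 15 (4-(tert-butyldimethylsilyloxy)pent-4-en-2-yl unit) | C=C(O[Si](C)(C)C(C)(C)C)[C@](C)(C#C)[C@@H](CN(C(=O)OC(C)(C)C)C(=O)OC(C)(C)C)CCC(OC(=O)C(C)(C)C)C#CCCO[Si](C)(C)C(C)(C)C | intermediate
17 | ynedione: 16 carrying a 3,4-dioxohex-1-yn-1-yl group in place of the ethynyl group | C=C(O[Si](C)(C)C(C)(C)C)[C@](C)(C#CC(=O)C(=O)CC)[C@@H](CN(C(=O)OC(C)(C)C)C(=O)OC(C)(C)C)CCC(OC(=O)C(C)(C)C)C#CCCO[Si](C)(C)C(C)(C)C | intermediate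
18 | allenyl pivalate: the hepta-3,4-dien-5-yl pivalate isomer of 17 | C=C(O[Si](C)(C)C(C)(C)C)[C@](C)(C#CC(=O)C(=O)CC)[C@@H](CN(C(=O)OC(C)(C)C)C(=O)OC(C)(C)C)CCC=C=C(OC(=O)C(C)(C)C)CCO[Si](C)(C)C(C)(C)C | intermediate (not isolated)
19 | (4S,5S)-5-{[bis(tert-butoxycarbonyl)amino]methyl}-4-[1-(tert-butyldimethylsilyloxy)vinyl]-1-[2-(tert-butyldimethylsilyloxy)ethyl]-4-methyl-2-oxo-3-(2-oxobutanoyl)-1,2,4,5,6,7-hexahydroazulen-1-yl pivalate (C1 epimers) | C=C(O[Si](C)(C)C(C)(C)C)[C@]1(C)C2=C(C(=O)C(=O)CC)C(=O)C(CCO[Si](C)(C)C(C)(C)C)(OC(=O)C(C)(C)C)C2=CCC[C@@H]1CN(C(=O)OC(C)(C)C)C(=O)OC(C)(C)C | intermediate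
20 | tricyclic ketol (rings A/C/D): the former vinyl CH2 of 19 bonded to the ring-proximal dione carbon, giving the (R)-tertiary alcohol that bears the propanoyl group; pivalate, silyl ether and N(Boc)2 retained | CCC(=O)[C@@]1(O)CC(=O)[C@]2(C)C3=C1C(=O)C(CCO[Si](C)(C)C(C)(C)C)(OC(=O)C(C)(C)C)C3=CCC[C@@H]2CN(C(=O)OC(C)(C)C)C(=O)OC(C)(C)C | intermediate
21 | primary alcohol: 20 without the O-silyl group | CCC(=O)[C@@]1(O)CC(=O)[C@]2(C)C3=C1C(=O)C(CCO)(OC(=O)C(C)(C)C)C3=CCC[C@@H]2CN(C(=O)OC(C)(C)C)C(=O)OC(C)(C)C | intermediate (not isolated)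
22 | tetracyclic pyran (rings A–D; ring A as CH keto tautomer, CH epimers) | CCC(=O)[C@@]1(O)CC(=O)[C@]2(C)C3=C1C(=O)C4CCOC(CC[C@@H]2CN(C(=O)OC(C)(C)C)C(=O)OC(C)(C)C)=C34 | intermediate
23 | primary ammonium trifluoroacetate of 22 (both Boc groups removed) | CCC(=O)[C@@]1(O)CC(=O)[C@]2(C)C3=C1C(=O)C4CCOC(CC[C@@H]2CN)=C34.OC(=O)C(F)(F)F | intermediate (not isolated)
24 | pentacyclic carbinolamine (rings A–E, N–H) | O=C1C2CCOC3=C2C2=C1[C@@](O)(C(=O)CC)C[C@@]4(O)NC[C@@H](CC3)[C@@]24C | intermediate (not isolated)
25 | O-deacetyl target (hexacycle A–F; ring A keto tautomer, CH epimers) | O=C1C2CCOC3=C2C2=C1[C@]1(O)C[C@@]4(O)N(C[C@@H](CC3)[C@@]24C)C[C@@H](C)C1=O | intermediate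
26 | CNP0309418.1 | CC(=O)OC1=C2CCOC3=C2C2=C1[C@]1(O)C[C@@]4(O)N(C[C@@H](CC3)[C@@]24C)C[C@@H](C)C1=O | target

**Totals**
Total step count: 16. Longest linear sequence: 16 steps, from (S)-epichlorohydrin 1; every other carbon comes from purchased reagents.

**Three steps most likely to fail, with fallbacks**

Step 12 (acyloxy shift and allenic Pauson–Khand). The alkyne is a strongly electron-poor ynedione that could chelate or decompose under the rhodium catalysts, and a seven-membered ring is closed. Fallback, setting out from 16 and returning at 19: metalate the terminal alkyne of 16 with LiN(SiMe3)2 (THF, −78 °C) and add it to 2-oxobutanal to give the alkynyl ketol F1, an ordinary propargylic alcohol instead of an ynedione. Subject F1 to the same Rh2(O2CCF3)4 then [Rh(CO)2Cl]2/CO sequence to obtain the cyclopentenone carbinol F2. Oxidise the secondary carbinol of F2 with Dess–Martin periodinane (NaHCO3, CH2Cl2) to reach 19, so the dione is revealed only after the cycloaddition.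

Step 13 (Mukaiyama aldol). Risks are Lewis-acid damage to the carbamates and silyl ether, competing attack at the alkylidene carbon or the outer dione carbonyl, and the wrong carbinol epimer. Fallback, from 19 to 20: brominate the silyl enol ether of 19 with NBS (THF, −78 °C) to the bromomethyl ketone F3. Treat F3 with activated Zn (THF, 0 °C) so that a zinc enolate adds to the dione in an intramolecular Reformatsky reaction under neutral, Lewis-acid-free conditions, giving 20.

Step 15 (Boc removal, carbinolamine, Mannich closure). A seven-membered Mannich ring closure in one pot competes with hydroxymethylation of the acidic ring A C–H, and it depends on the carbinol and methyl centres equilibrating. Fallback, from 22 to 25: remove the Boc groups (CF3CO2H, then NaHCO3) and isolate the carbinolamine 24. Convert 24 with paraformaldehyde in MeOH into the N-(methoxymethyl) carbinolamine F4. Ionise F4 with TMSOTf/Et3N (CH2Cl2, −78 → 0 °C), which also forms the silyl enol ether of the propanoyl ketone, so that the iminium–enol silane cyclisation gives 25 after acidic methanol work-up.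

**Further compounds**

F1 | step 12 | alkynyl ketol: 16 carrying a 3-hydroxy-4-oxohex-1-yn-1-yl group in place of the ethynyl group | C=C(O[Si](C)(C)C(C)(C)C)[C@](C)(C#CC(O)C(=O)CC)[C@@H](CN(C(=O)OC(C)(C)C)C(=O)OC(C)(C)C)CCC(OC(=O)C(C)(C)C)C#CCCO[Si](C)(C)C(C)(C)C
F2 | step 12 | cyclopentenone carbinol: 19 with CH(OH) in place of the ring-proximal dione carbonyl | C=C(O[Si](C)(C)C(C)(C)C)[C@]1(C)C2=C(C(O)C(=O)CC)C(=O)C(CCO[Si](C)(C)C(C)(C)C)(OC(=O)C(C)(C)C)C2=CCC[C@@H]1CN(C(=O)OC(C)(C)C)C(=O)OC(C)(C)C
F3 | step 13 | bromomethyl ketone: 19 with C(=O)CH2Br in place of the silyl enol ether | BrCC(=O)[C@]1(C)C2=C(C(=O)C(=O)CC)C(=O)C(CCO[Si](C)(C)C(C)(C)C)(OC(=O)C(C)(C)C)C2=CCC[C@@H]1CN(C(=O)OC(C)(C)C)C(=O)OC(C)(C)C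
F4 | step 15 | N-(methoxymethyl) carbinolamine: 24 with N–CH2OCH3 in place of N–H | O=C1C2CCOC3=C2C2=C1[C@@](O)(C(=O)CC)C[C@@]4(O)N(COC)C[C@@H](CC3)[C@@]24C
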